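The plan rests on cutting the O1–C2 bond of ring B. C2 carries the ring oxygen and lies β to the C4 ketone, and its methyl is cis to the C3 methyl. That pattern is what results when a phenol oxygen (on C8a) adds to an ortho-tigloyl ketone and the enol is then protonated kinetically. One quinine-mediated oxa-Michael closure therefore forms ring B and sets C2 and C3 together. Its substrate is an enantiopure 4-phenyldihydrocoumarin. It carries the tigloyl group between the lactone oxygen and the only free phenol, the lavandulyl chain beside that phenol, and a silyl ether on the remaining para oxygen. Dearomative prenylation at C8 and opening of the lactone (ring C) complete the target.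

Key step: step 12

Remark (numbering): coumarin (chroman-2-one) numbering is used up to the substrate of the key step. From its product onward the chroman-4-one numbering of the target applies (ring A = carbocycle C4a–C8a, ring B = pyranone O1–C4, ring C = lactone bridging O5 and C6).
Remark (stereochemical bookkeeping): the target is 2R,3S (methyls cis), 8S, R at the benzylic carbon and R at the lavandulyl carbon. The lavandulyl centre keeps its geometry throughout, but it is labelled S in the alcohol, its ester, the iodide and the organometallic reagents, and R once its CH2 is bound to ring carbon, because the CIP ranking changes.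
Remark (facial situation at C8): in the closed lactone the ring C phenyl and both ring B methyls lie on the ring A face that must receive the prenyl group. The substrate therefore cannot be relied on, and a chiral catalyst is used.
Assumption: the sense of induction of the chiral ligands in steps 3 and 15 is not safely predictable for these substrates. The antipode named in step 3 is the working choice and is swapped for its mirror image if the first assay shows the opposite sense. In step 15 the first assay settles the choice.

Step 1
Reactants: 1 phloroglucinol; 2 ethyl benzoylacetate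
Product: 3 5,7-dihydroxy-4-phenylcoumarin
Conditions: conc. H2SO4, 0 °C → rt
Reagents that add atoms: none
Why: Pechmann condensation (transesterification, ring-closing hydroxyalkylation, dehydration) on the threefold-symmetric triol can give only one coumarin.

Step 2
Reactants: 3 5,7-dihydroxy-4-phenylcoumarin
Product: 4 5,7-diisopropoxy-4-phenylcoumarin
Conditions: 2-bromopropane (4 equiv), K2CO3 (4 equiv), DMF, 60 °C
Reagents that add atoms: 2-bromopropane, CC(C)Br
Why: Williamson etherification caps both phenols with groups that survive silane and SnCl4 yet leave with BCl3, so no silane is wasted in step 3 and no free ortho-phenol can close onto the tigloyl group in step 4.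

Step 3
Reactants: 4 5,7-diisopropoxy-4-phenylcoumarin
Product: 6 (4R)-5,7-diisopropoxy-4-phenylchroman-2-one, via silyl ketene acetal 5 (not isolated)
Conditions: Cu(OAc)2·H2O (3 mol%), (R)-DTBM-SEGPHOS (3.3 mol%), (EtO)2MeSiH (2 equiv), toluene, 0 °C → rt, no alcohol additive; then 1 M HCl/THF, 0 °C
Reagents that add atoms: diethoxy(methyl)silane, CCO[SiH](C)OCC (silyl group of 5 only)
Why: Copper-hydride-catalysed asymmetric conjugate reduction delivers hydride from the ligated L*CuH to one face of C4 and so sets C4 as R, and leaving out any alcohol parks the product as silyl ketene acetal 5, which blocks 1,2-reduction of the lactone until the acidic work-up.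

Step 4
Reactants: 6 (4R)-5,7-diisopropoxy-4-phenylchroman-2-one; 7 tigloyl chloride
Product: 8 (4R)-5,7-diisopropoxy-4-phenyl-8-tigloylchroman-2-one
Conditions: SnCl4 (1.5 equiv), CH2Cl2, −20 → 0 °C
Reagents that add atoms: none
Why: Friedel–Crafts acylation should go to C8, which is para to the 5-alkoxy and ortho to the 7-alkoxy group and is flanked on one side only by the tied-back ring oxygen, whereas C6 is wedged between two isopropoxy groups.

Step 5
Reactants: 8 (4R)-5,7-diisopropoxy-4-phenyl-8-tigloylchroman-2-one
Product: 9 (4R)-5,7-dihydroxy-4-phenyl-8-tigloylchroman-2-one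
Conditions: BCl3 (4 equiv), CH2Cl2, −78 → 0 °C; then ice water
Reagents that add atoms: none
Why: Lewis-acid dealkylation of aryl isopropyl ethers runs cold enough to spare lactone, enone and C4, the boron chelate between O7 and the ketone holds the phenol back from the enone, and the step is placed before the acid-sensitive lavandulyl chain arrives.

Step 6
Reactants: 9 (4R)-5,7-dihydroxy-4-phenyl-8-tigloylchroman-2-one
Product: 10 (4R)-5-(tert-butyldimethylsilyloxy)-7-hydroxy-4-phenyl-8-tigloylchroman-2-one
Conditions: TBSCl (1.05 equiv), imidazole (1.5 equiv), CH2Cl2, 0 °C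
Reagents that add atoms: tert-butyldimethylsilyl chloride, CC(C)(C)[Si](C)(C)Cl
Why: Chemoselective silylation is expected because the 7-OH is locked in a hydrogen bond to the C8 ketone, so only the free and more acidic 5-OH reacts.

Step 7
Reactants: 10 (4R)-5-(tert-butyldimethylsilyloxy)-7-hydroxy-4-phenyl-8-tigloylchroman-2-one
Product: 11 (4R)-5-(tert-butyldimethylsilyloxy)-7-hydroxy-6-iodo-4-phenyl-8-tigloylchroman-2-one
Conditions: NIS (1.05 equiv), CF3CO2H (10 mol%), MeCN, 0 °C, dark
Reagents that add atoms: N-iodosuccinimide, O=C1CCC(=O)N1I
Why: Electrophilic aromatic iodination can strike only C6, the last open ring position, which is activated by both flanking oxygens, while the electron-poor tigloyl alkene stays inert.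

Step 8
Reactants: 12 racemic lavandulol
Product: 13 (S)-lavandulyl hydrogen succinate
Conditions: porcine pancreatic lipase, succinic anhydride (0.5 equiv), Et2O, rt, stopped near 40% conversion; acid ester taken into aq Na2CO3 and released with dilute HCl
Reagents that add atoms: succinic anhydride, O=C1CCC(=O)O1
Why: In this lipase-catalysed kinetic resolution by acylation the enzyme is expected to esterify the S alcohol faster, so the stereocentre is selected rather than made, and the acid handle lets the ester be separated from the untouched R alcohol by base extraction.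

Step 9
Reactants: 13 (S)-lavandulyl hydrogen succinate
Product: 14 (S)-lavandulol
Conditions: NaOH (2.5 equiv), MeOH/H2O, rt; aqueous layer neutralised with HCl
Reagents that add atoms: none
Why: Plain ester saponification does not touch the allylic stereocentre.

Step 10
Reactants: 14 (S)-lavandulol
Product: 15 (S)-lavandulyl iodide
Conditions: I2, PPh3, imidazole, CH2Cl2, 0 °C → rt, dark
Reagents that add atoms: iodine, II
Why: Appel iodination displaces the activated primary oxygen by SN2 at CH2, one carbon away from the stereocentre, which is therefore retained.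

Step 11
Reactants: 11 (4R)-5-(tert-butyldimethylsilyloxy)-7-hydroxy-6-iodo-4-phenyl-8-tigloylchroman-2-one; 15 (S)-lavandulyl iodide
Product: 20 (4R)-5-(tert-butyldimethylsilyloxy)-7-hydroxy-6-[(2R)-lavandulyl]-4-phenyl-8-tigloylchroman-2-one, via aryl iodide trimethylsilyl ether 16 (not isolated), via lavandulyllithium 17 (not isolated), via lavandulylzinc bromide 18 (not isolated), via coupled trimethylsilyl ether 19 (not isolated)
Conditions: (a) 11, BSA (1.5 equiv), THF, 40 °C, then volatiles removed; (b) 15 (1.5 equiv), t-BuLi (3.1 equiv), Et2O/pentane, −78 °C, then ZnBr2 (1.6 equiv) in THF, −78 °C → rt; (c) a + b, Pd(OAc)2 (5 mol%), SPhos (10 mol%), THF, rt; (d) 10% aq citric acid/MeOH, 0 °C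
Reagents that add atoms: N,O-bis(trimethylsilyl)acetamide, CC(=N[Si](C)(C)C)O[Si](C)(C)C (silyl group of 16 and 19); tert-butyllithium, [Li]C(C)(C)C (lithium of 17); ZnBr2, Br[Zn]Br (zinc and bromine of 18)
Why: In this Negishi sp2–sp3 cross-coupling the transient silylation removes the one acidic proton and prevents ring closure of a zinc phenoxide, iodine–lithium exchange at −78 °C avoids the radical vinyl shift that direct zinc insertion could cause, and the bulky biarylphosphine favours reductive elimination over β-hydride loss, so the lavandulyl centre is carried over unchanged.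

Step 12
Reactants: 20 (4R)-5-(tert-butyldimethylsilyloxy)-7-hydroxy-6-[(2R)-lavandulyl]-4-phenyl-8-tigloylchroman-2-one
Product: 21 silyl-protected tricyclic cis-chromanone lactone (2R,3S; C7 OTBS; C8 lavandulyl; ring C intact)
Conditions: quinine (0.3 equiv), PhCl, 10 °C, followed closely; at full conversion cold 10% aq citric acid wash
Reagents that add atoms: none
Why: The quinuclidine nitrogen of quinine takes up the proton of the only free phenol while the alkaloid hydroxyl hydrogen-bonds the tigloyl carbonyl, and the ion-paired phenoxide oxygen adds to the β-carbon of the enone to give an enol that is then protonated at C3. The closest known reaction type is the cinchona-alkaloid-mediated intramolecular oxa-Michael addition of ortho-tigloylphenols to cis-2,3-dimethylchroman-4-ones. Ring B closes in the 6-endo-trig mode by forming O1–C2. C2 (R) is controlled by the alkaloid, which presents one enone face to the phenoxide within the ion pair, and C3 (S) by kinetic protonation of the enol on the face away from the pseudo-axial C2 methyl, which leaves the two methyls cis. The step needs a single nucleophilic oxygen and a single acidic site: the lactone of ring C holds the other ortho oxygen, and the silyl ether masks the more acidic para phenol that would otherwise pair with the base and drain the enone of electrophilicity. Cis/trans integrity is secured by the weak base, the apolar solvent, the low temperature and the acid wash at full conversion.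

Step 13
Reactants: 21 silyl-protected tricyclic cis-chromanone lactone
Product: 22 tricyclic cis-chromanone lactone with free C7 phenol
Conditions: n-Bu4NF (1.1 equiv), AcOH (1.5 equiv), THF, 0 °C
Reagents that add atoms: none
Why: Fluoride desilylation buffered with acetic acid frees the C7 phenol without building up a base able to epimerise C3 or open the lactone.

Step 14
Reactants: 23 prenol
Product: 24 tert-butyl prenyl carbonate
Conditions: Boc2O (1.2 equiv), n-Bu4NHSO4 (5 mol%), 30% aq NaOH, CH2Cl2, 0 °C → rt
Reagents that add atoms: di-tert-butyl dicarbonate, CC(C)(C)OC(=O)OC(=O)OC(C)(C)C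
Why: Phase-transfer O-acylation of a primary allylic alcohol with Boc2O is a standard entry to tert-butyl allylic carbonates.

Step 15
Reactants: 22 tricyclic cis-chromanone lactone with free C7 phenol; 24 tert-butyl prenyl carbonate
Product: 25 dearomatised (8S)-8-lavandulyl-8-prenyl dienone enol lactone
Conditions: Pd2(dba)3·CHCl3 (2.5 mol%), DACH-phenyl diphosphine [trans-N,N'-bis(2-diphenylphosphinobenzoyl)cyclohexane-1,2-diamine] (7.5 mol%, the enantiomer that delivers the 8S product), 24 (1.3 equiv), toluene, 0 °C → rt
Reagents that add atoms: none
Why: Proposed new method: zerovalent palladium ionises 24 to a π-prenyl complex, CO2 and tert-butoxide, which only has to deprotonate the acidic C7 phenol; O-prenylation of this para-acylphenoxide should be reversible under the catalyst whereas C–C bond formation is not, C8 (primary alkyl substituent) is more open than C6 (secondary benzylic ring carbon), attack at the unsubstituted allyl terminus gives the linear prenyl group, and the chiral diphosphine pocket rather than the substrate chooses the ring A face so that C8 becomes S; the closest known reaction types are the Tsuji–Trost-type asymmetric allylic dearomatisation of 2-naphthols and the racemic palladium-catalysed dearomative allylation of phloroglucinol ethers.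

Step 16
Reactants: 25 dearomatised (8S)-8-lavandulyl-8-prenyl dienone enol lactone
Product: 26 target acid CNP0150579.4
Conditions: LiOH (3 equiv), THF/H2O 3:1, 0 °C, short; then cold 0.5 M HCl to pH 3
Reagents that add atoms: lithium hydroxide, [Li+].[OH-]
Why: Saponification of this vinylogous-anhydride-type enol lactone should be very fast at 0 °C, and the delocalised enolate–carboxylate dianion formed at once lowers the acidity of C3–H, so the cis methyls and C8 are kept.

Compound list
1 | phloroglucinol (benzene-1,3,5-triol) | Oc1cc(O)cc(O)c1 | starting material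
2 | ethyl benzoylacetate | CCOC(=O)CC(=O)c1ccccc1 | starting material
3 | 5,7-dihydroxy-4-phenylcoumarin | O=C1C=C(c2ccccc2)c2c(O)cc(O)cc2O1 | intermediate
4 | 5,7-diisopropoxy-4-phenylcoumarin | CC(C)Oc1cc(OC(C)C)c2C(c3ccccc3)=CC(=O)Oc2c1 | intermediate
5 | (4R)-2-[diethoxy(methyl)silyloxy]-5,7-diisopropoxy-4-phenyl-4H-chromene (silyl ketene acetal, not isolated) | CC(C)Oc1cc(OC(C)C)c2[C@@H](c3ccccc3)C=C(O[Si](C)(OCC)OCC)Oc2c1 | intermediate
6 | (4R)-5,7-diisopropoxy-4-phenylchroman-2-one | CC(C)Oc1cc(OC(C)C)c2[C@@H](c3ccccc3)CC(=O)Oc2c1 | intermediate
7 | tigloyl chloride, (E)-2-methylbut-2-enoyl chloride | C/C=C(\C)C(Cl)=O | starting material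
8 | (4R)-5,7-diisopropoxy-8-[(E)-2-methylbut-2-enoyl]-4-phenylchroman-2-one | CC(C)Oc1cc(OC(C)C)c2[C@@H](c3ccccc3)CC(=O)Oc2c1C(=O)/C(C)=C/C | intermediate
9 | (4R)-5,7-dihydroxy-8-[(E)-2-methylbut-2-enoyl]-4-phenylchroman-2-one | Oc1cc(O)c2[C@@H](c3ccccc3)CC(=O)Oc2c1C(=O)/C(C)=C/C | intermediate
10 | (4R)-5-(tert-butyldimethylsilyloxy)-7-hydroxy-8-[(E)-2-methylbut-2-enoyl]-4-phenylchroman-2-one | Oc1cc(O[Si](C)(C)C(C)(C)C)c2[C@@H](c3ccccc3)CC(=O)Oc2c1C(=O)/C(C)=C/C | intermediate
11 | (4R)-5-(tert-butyldimethylsilyloxy)-7-hydroxy-6-iodo-8-[(E)-2-methylbut-2-enoyl]-4-phenylchroman-2-one | Oc1c(I)c(O[Si](C)(C)C(C)(C)C)c2[C@@H](c3ccccc3)CC(=O)Oc2c1C(=O)/C(C)=C/C | intermediate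
12 | racemic lavandulol, 5-methyl-2-(prop-1-en-2-yl)hex-4-en-1-ol | C=C(C)C(CC=C(C)C)CO | starting material
13 | (S)-lavandulyl hydrogen succinate | C=C(C)[C@H](CC=C(C)C)COC(=O)CCC(=O)O | intermediate
14 | (S)-lavandulol | C=C(C)[C@H](CC=C(C)C)CO | intermediate
15 | (S)-lavandulyl iodide, (3S)-3-(iodomethyl)-2,6-dimethylhepta-1,5-diene | C=C(C)[C@H](CC=C(C)C)CI | intermediate
16 | 7-O-trimethylsilyl ether of 11 (4R, not isolated) | C[Si](C)(C)Oc1c(I)c(O[Si](C)(C)C(C)(C)C)c2[C@@H](c3ccccc3)CC(=O)Oc2c1C(=O)/C(C)=C/C | intermediate
17 | (S)-lavandulyllithium (geometry of 15 retained, not isolated) | C=C(C)[C@H](CC=C(C)C)C[Li] | intermediate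
18 | (S)-lavandulylzinc bromide (geometry of 15 retained, not isolated) | C=C(C)[C@H](CC=C(C)C)C[Zn]Br | intermediate
19 | 7-O-trimethylsilyl ether of 20 (not isolated) | C=C(C)[C@H](CC=C(C)C)Cc1c(O[Si](C)(C)C(C)(C)C)c2[C@@H](c3ccccc3)CC(=O)Oc2c(C(=O)/C(C)=C/C)c1O[Si](C)(C)C | intermediate
20 | (4R)-5-(tert-butyldimethylsilyloxy)-7-hydroxy-6-[(2R)-5-methyl-2-(prop-1-en-2-yl)hex-4-enyl]-8-[(E)-2-methylbut-2-enoyl]-4-phenylchroman-2-one (substrate of the key step) | C=C(C)[C@H](CC=C(C)C)Cc1c(O[Si](C)(C)C(C)(C)C)c2[C@@H](c3ccccc3)CC(=O)Oc2c(C(=O)/C(C)=C/C)c1O | intermediate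
21 | (4R,8R,9S)-5-(tert-butyldimethylsilyloxy)-8,9-dimethyl-6-[(2R)-lavandulyl]-4-phenyl-3,4,8,9-tetrahydro-2H,10H-pyrano[2,3-f]chromene-2,10-dione; in chroman numbering 2R,3S cis-dimethyl, C7 OTBS, C8 lavandulyl, ring C lactone with R benzylic carbon | C=C(C)[C@H](CC=C(C)C)Cc1c(O[Si](C)(C)C(C)(C)C)c2[C@@H](c3ccccc3)CC(=O)Oc2c2c1O[C@H](C)[C@H](C)C2=O | intermediate
22 | (4R,8R,9S)-5-hydroxy-8,9-dimethyl-6-[(2R)-lavandulyl]-4-phenyl-3,4,8,9-tetrahydro-2H,10H-pyrano[2,3-f]chromene-2,10-dione; in chroman numbering free C7 phenol | C=C(C)[C@H](CC=C(C)C)Cc1c(O)c2[C@@H](c3ccccc3)CC(=O)Oc2c2c1O[C@H](C)[C@H](C)C2=O | intermediate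
23 | prenol, 3-methylbut-2-en-1-ol | CC(C)=CCO | starting material
24 | tert-butyl 3-methylbut-2-enyl carbonate | CC(C)=CCOC(=O)OC(C)(C)C | intermediate
25 | dearomatised enol lactone; in chroman numbering (2R,3S,8S)-8-[(2R)-lavandulyl]-2,3-dimethyl-8-prenyl-4,7-dioxo dienone with ring C lactone from O5 to the R benzylic carbon on C6 | C=C(C)[C@H](CC=C(C)C)C[C@]1(CC=C(C)C)C(=O)C3=C(OC(=O)C[C@@H]3c4ccccc4)C2=C1O[C@H](C)[C@H](C)C2=O | intermediate
26 | CNP0150579.4, (3R)-3-[(2R,3S,8S)-5-hydroxy-8-[(2R)-lavandulyl]-2,3-dimethyl-4,7-dioxo-8-prenyl-3,4,7,8-tetrahydro-2H-chromen-6-yl]-3-phenylpropanoic acid | C=C(C)[C@H](CC=C(C)C)C[C@]1(CC=C(C)C)C(=O)C([C@H](CC(=O)O)c2ccccc2)=C(O)C2=C1O[C@H](C)[C@H](C)C2=O | target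

Total step count: 16. Longest linear sequence: 12 (steps 1–7, 11–13, 15, 16).

Steps most likely to fail

Step 15. Several processes could go wrong.
- O-prenylation may not revert.
- Attack may compete through C6.
- Facial discrimination at C8 may be weak, because the face to be alkylated is the one already occupied by the ring C phenyl and the ring B methyls.

The fallback uses known chemistry, the alkylative dearomatisation of acylphloroglucinols with prenyl bromide in aqueous alkali, and sets out from 22. Aqueous KOH at 0 °C opens ring C to the salt of the seco acid F1. There two phenoxides (O7 ortho, O5 para) activate C8, and the phenyl group no longer sits over ring A. Prenyl bromide is added to the same flask, and C-alkylation should prefer C8 over C6, which carries a secondary benzylic carbon. Acidification should give 26 beside the 8R epimer F2, and the two diastereomers are separated by preparative HPLC. The fallback comes back at 26, makes steps 14 to 16 unnecessary, and trades catalyst control for a separation.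

Step 12. Several processes could go wrong.
- Closure may be slow next to the bulky lavandulyl chain.
- Facial selectivity at C2 may be modest.
- The cis ketone may drift to trans during a long reaction.
- The lactone may transfer its acyl group to the alkaloid hydroxyl.

The fallback sets the two stereocentres in separate operations and sets out from 20. The closure is run to equilibrium (quinine, then Et3N), which should collect the material as the trans ketone F3. C2 epimers are diastereomers here, because of C4 and the lavandulyl centre, and can be removed by chromatography. TMSOTf/Et3N in CH2Cl2 at 0 °C turns F3 into the enol silane F4, which erases C3. Any silyl ketene acetal formed at the lactone is harmless, because its α-carbon is not stereogenic. Protonation with cold methanolic citric acid should occur anti to the pseudo-axial C2 methyl and bring the material back to the route at 21.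

Step 3. Several processes could go wrong.
- Hydride delivery to the peri-crowded, diaryl-substituted C4 may be sluggish.
- Discrimination between the two aryl groups may be insufficient.
- The lactone may be over-reduced.

The fallback makes the C4 centre by C–C instead of C–H bond formation and sets out from 1. Condensation with ethyl propiolate (ZnCl2, 100 °C) gives 5,7-dihydroxycoumarin F5, and 2-bromopropane/K2CO3 in DMF gives 5,7-diisopropoxycoumarin F6. Rhodium-catalysed asymmetric 1,4-addition of phenylboronic acid (Rh(acac)(C2H4)2, (R)-SEGPHOS, dioxane/H2O, 60 °C) then places the phenyl group on C4. The route is rejoined at 6.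

Further compounds
F1 | step 15 | seco acid, (3R)-3-[(2R,3S)-5,7-dihydroxy-8-[(2R)-lavandulyl]-2,3-dimethyl-4-oxochroman-6-yl]-3-phenylpropanoic acid | C=C(C)[C@H](CC=C(C)C)Cc1c(O)c([C@H](CC(=O)O)c2ccccc2)c(O)c2c1O[C@H](C)[C@H](C)C2=O
F2 | step 15 | 8R epimer of 26 | C=C(C)[C@H](CC=C(C)C)C[C@@]1(CC=C(C)C)C(=O)C([C@H](CC(=O)O)c2ccccc2)=C(O)C2=C1O[C@H](C)[C@H](C)C2=O
F3 | step 12 | trans ketone, (2R,3R) isomer of 21 | C=C(C)[C@H](CC=C(C)C)Cc1c(O[Si](C)(C)C(C)(C)C)c2[C@@H](c3ccccc3)CC(=O)Oc2c2c1O[C@H](C)[C@@H](C)C2=O
F4 | step 12 | enol silane, (2R)-4-trimethylsilyloxy-2H-chromene derived from F3 | C=C(C)[C@H](CC=C(C)C)Cc1c(O[Si](C)(C)C(C)(C)C)c2[C@@H](c3ccccc3)CC(=O)Oc2c2c1O[C@H](C)C(C)=C2O[Si](C)(C)C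
F5 | step 3 | 5,7-dihydroxycoumarin | O=C1C=Cc2c(O)cc(O)cc2O1
F6 | step 3 | 5,7-diisopropoxycoumarin | O=C1C=Cc2c(OC(C)C)cc(OC(C)C)cc2O1
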